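A direct plan would lithiate the allyl ether A1 (2-allyloxy-1,3-dimethoxybenzene) at the ether carbon, pass the anion to a stoichiometric pinene-derived dialkylborane and add the resulting (Z)-γ-aryloxyallylborane to 3,4,5-trimethoxybenzaldehyde A2, forming the C1–C2 bond and both stereocentres of the homoallylic alcohol A3.
Ozonolysis with borohydride work-up would then turn the vinyl group into the CH2OH group of the diol A4, and an iridium-catalysed C–H borylation followed by a palladium-catalysed coupling with an allyl halide would add the 4-allyl group last.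
Weak point 1, the asymmetric allylboration: it would rest on a cryogenic s-BuLi deprotonation of an aryl allyl ether that can also be lithiated next to its methoxy groups or undergo Wittig rearrangement, on a chain of intermediates that cannot be isolated, and on a full equivalent of chiral borane.
Weak point 2, the unmasking of CH2OH by ozonolysis: it builds nothing, and because ozone would also cut the allyl group of the target, it forces the route to carry an aryl ether ring that lacks this group.
Weak point 3, the late borylation and allylation of the unprotected diol: two noble-metal steps would be spent at the very end on a substituent that can be bought in place, with the risk of allyl-to-propenyl migration.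

**Retrosynthetic overview**
The target 7 is cut at the C2–O aryl ether bond and taken back to the β-keto ester oxidation level (C1 as ketone, C3 as ethyl ester): 7 from the syn hydroxy ester 6 by ester reduction, 6 from the racemic α-aryloxy β-keto ester 4, 4 from 4-allyl-2,6-dimethoxyphenol 3 and the α-chloro keto ester 2, 2 from the commercial keto ester 1.
The feature used is the C1(OH)–C2(OAr) pair of the propane chain: in 4 the C2–H lies between two carbonyl groups and racemises freely, so one enantioselective hydride transfer to C1 under dynamic kinetic resolution should set C1 and C2 together and funnel both enantiomers of 4 into the (1R,2R) series.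
No ring is formed; both benzene rings are bought with every substituent in place, the allyl group included.
The design needs no organolithium or chiral borane step, no ozonolysis and no late C–H functionalisation, and no oxidant or olefin-active metal meets the allyl group.

Key step: step 3

Assumption: the sense of induction of RuCl[(S,S)-TsDPEN](p-cymene) is taken over from simple aryl ketones, which corresponds to hydride delivery to the Si face of the ketone of 4; if the substrate responded in the opposite sense, the (R,R) complex would be used with no other change.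

Step 1
Reactants: 1 ethyl 3-oxo-3-(3,4,5-trimethoxyphenyl)propanoate
Product: 2 ethyl 2-chloro-3-oxo-3-(3,4,5-trimethoxyphenyl)propanoate (racemic)
Conditions: SO2Cl2 (1.05 equiv), CH2Cl2, 0 °C to rt
Reagents that add atoms: sulfuryl chloride, O=S(=O)(Cl)Cl
Why: Electrophilic α-chlorination of the enol of a β-keto ester, which should be much faster than chlorination of the acyl-deactivated arene, and the stereocentre formed is racemic and labile.

Step 2
Reactants: 2 ethyl 2-chloro-3-oxo-3-(3,4,5-trimethoxyphenyl)propanoate; 3 4-allyl-2,6-dimethoxyphenol (methoxyeugenol)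
Product: 4 ethyl 2-(4-allyl-2,6-dimethoxyphenoxy)-3-oxo-3-(3,4,5-trimethoxyphenyl)propanoate (racemic)
Conditions: K2CO3, acetone, reflux
Reagents that add atoms: none
Why: Williamson-type SN2 displacement of a carbonyl-activated secondary chloride by the phenoxide forms the C2–O aryl ether bond with the allyl group already in place, and C2 is left racemic on purpose because step 3 corrects it.

Step 3
Reactants: 4 ethyl 2-(4-allyl-2,6-dimethoxyphenoxy)-3-oxo-3-(3,4,5-trimethoxyphenyl)propanoate (racemic)
Product: 6 ethyl (2S,3R)-2-(4-allyl-2,6-dimethoxyphenoxy)-3-hydroxy-3-(3,4,5-trimethoxyphenyl)propanoate, via enol tautomer 5 (not isolated)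
Conditions: RuCl[(S,S)-TsDPEN](p-cymene) (1 mol %), HCO2H–Et3N (5:2), CH2Cl2, 30 °C
Reagents that add atoms: none
Why: Noyori–Ikariya asymmetric transfer hydrogenation with dynamic kinetic resolution: the ruthenium hydride formed from the catalyst and formate transfers hydride from Ru and a proton from N–H to the ketone through an outer-sphere six-membered transition state, while Et3N interconverts the enantiomers of unreacted 4 through enol 5 faster than the slow-reacting one is reduced. The closest known reaction type is the syn-selective transfer hydrogenation of α-alkoxy β-keto esters of aryl ketones under dynamic kinetic resolution, and no ring is closed. The carbinol centre (3R here, C1 of the target) is set by the catalyst, whose η6-arene holds the trimethoxyphenyl ring by a C–H/π contact so that the (S,S) complex delivers hydride to the Si face. The aryloxy centre (2S here, C2 of the target) is set by selection of the (S)-enantiomer of 4, which can place its C2–OAr bond antiperiplanar to the incoming hydride in a Felkin–Anh-type arrangement, and this gives the syn relationship. The step needs ketone-over-alkene chemoselectivity, which the outer-sphere mechanism should secure because the coordinatively saturated Ru–H cannot insert or isomerise the allyl group. It also needs irreversibility, which loss of CO2 from formic acid secures, so the electron-rich benzylic alcohol is not dehydrogenated again.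

Step 4
Reactants: 6 ethyl (2S,3R)-2-(4-allyl-2,6-dimethoxyphenoxy)-3-hydroxy-3-(3,4,5-trimethoxyphenyl)propanoate
Product: 7 (1R,2R)-2-(4-allyl-2,6-dimethoxyphenoxy)-1-(3,4,5-trimethoxyphenyl)propane-1,3-diol (target)
Conditions: NaBH4, THF–H2O (3:1), 0 °C to rt
Reagents that add atoms: none
Why: Borohydride reduction of an ester activated by its α-aryloxy and β-hydroxy groups leaves the allyl group and both stereocentres untouched, and the descriptor at the aryloxy carbon changes from S to R only because CH2OH ranks below the carbinol carbon whereas CO2Et ranked above it.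

**Compound list**
1 | ethyl 3-oxo-3-(3,4,5-trimethoxyphenyl)propanoate | CCOC(=O)CC(=O)c1cc(OC)c(OC)c(OC)c1 | starting material
2 | ethyl 2-chloro-3-oxo-3-(3,4,5-trimethoxyphenyl)propanoate (racemic) | CCOC(=O)C(Cl)C(=O)c1cc(OC)c(OC)c(OC)c1 | intermediate
3 | 4-allyl-2,6-dimethoxyphenol (methoxyeugenol) | C=CCc1cc(OC)c(O)c(OC)c1 | starting material
4 | ethyl 2-(4-allyl-2,6-dimethoxyphenoxy)-3-oxo-3-(3,4,5-trimethoxyphenyl)propanoate (racemic) | CCOC(=O)C(Oc1c(OC)cc(CC=C)cc1OC)C(=O)c1cc(OC)c(OC)c(OC)c1 | intermediate
5 | ethyl (E)-2-(4-allyl-2,6-dimethoxyphenoxy)-3-hydroxy-3-(3,4,5-trimethoxyphenyl)prop-2-enoate (enol of 4) | CCOC(=O)/C(Oc1c(OC)cc(CC=C)cc1OC)=C(\O)c1cc(OC)c(OC)c(OC)c1 | intermediate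
6 | ethyl (2S,3R)-2-(4-allyl-2,6-dimethoxyphenoxy)-3-hydroxy-3-(3,4,5-trimethoxyphenyl)propanoate | C=CCc1cc(OC)c(O[C@H](C(=O)OCC)[C@H](O)c2cc(OC)c(OC)c(OC)c2)c(OC)c1 | intermediate
7 | (1R,2R)-2-(4-allyl-2,6-dimethoxyphenoxy)-1-(3,4,5-trimethoxyphenyl)propane-1,3-diol (CNP0308568.1) | C=CCc1cc(OC)c(O[C@H](CO)[C@H](O)c2cc(OC)c(OC)c(OC)c2)c(OC)c1 | target

Total step count: 4. Longest linear sequence: 4 steps (1 to 2 to 4 to 6 to 7); phenol 3 enters in step 2.

**Steps most likely to fail**

Step 3 (key step). Racemisation of the bulky α-aryloxy keto ester might not keep pace with reduction, or the syn preference might be eroded, so that diastereo- and enantiocontrol would fall short. The fallback is an auxiliary-controlled glycolate aldol reaction that sets out from 3 and comes back to the route at the target 7. Phenol 3 would be alkylated with chloroacetic acid (aq NaOH, reflux) to (4-allyl-2,6-dimethoxyphenoxy)acetic acid F1. F1 would be coupled through its pivaloyl mixed anhydride with (S)-4-benzyloxazolidin-2-one (PivCl, Et3N, LiCl, THF) to (S)-4-benzyl-3-[(4-allyl-2,6-dimethoxyphenoxy)acetyl]oxazolidin-2-one F2. The (Z)-boron enolate of F2 (Bu2BOTf, i-Pr2NEt, CH2Cl2, −78 °C) should add to 3,4,5-trimethoxybenzaldehyde A2 through a Zimmerman–Traxler chair to give the Evans syn aldol adduct (S)-4-benzyl-3-[(2S,3R)-2-(4-allyl-2,6-dimethoxyphenoxy)-3-hydroxy-3-(3,4,5-trimethoxyphenyl)propanoyl]oxazolidin-2-one F3. Reductive removal of the auxiliary (LiBH4, THF, 0 °C) should give 7 directly.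

Step 2. The hindered phenoxide might substitute slowly while chloride 2 is tied up as its enolate or is dechlorinated by halophilic attack. The fallback is a crossed Claisen acylation that sets out from 3 and comes back to the route at 4, and it also replaces step 1. Phenol 3 would be alkylated with ethyl bromoacetate (K2CO3, acetone) to ethyl 2-(4-allyl-2,6-dimethoxyphenoxy)acetate F4. The lithium enolate of F4 (LiN(SiMe3)2, 2.2 equiv, THF, −78 °C) would be acylated with 3,4,5-trimethoxybenzoyl chloride to give 4.

Step 4. Under the basic aqueous hydride conditions the β-hydroxy ester might undergo retro-aldol cleavage and re-addition, which would scramble both centres, or the reduction might stall. The fallback is a protect, reduce, deprotect sequence that sets out from 6 and comes back to the route at 7. Silylation of 6 (t-BuMe2SiOTf, 2,6-lutidine, CH2Cl2, 0 °C) would give ethyl (2S,3R)-2-(4-allyl-2,6-dimethoxyphenoxy)-3-(tert-butyldimethylsilyloxy)-3-(3,4,5-trimethoxyphenyl)propanoate F5, which can no longer fragment. Reduction with i-Bu2AlH (CH2Cl2, −78 to 0 °C) would give (2R,3R)-2-(4-allyl-2,6-dimethoxyphenoxy)-3-(tert-butyldimethylsilyloxy)-3-(3,4,5-trimethoxyphenyl)propan-1-ol F6. Desilylation with Bu4NF (THF, 0 °C) would give 7.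

**Further compounds**
F1 | step 3 | (4-allyl-2,6-dimethoxyphenoxy)acetic acid | C=CCc1cc(OC)c(OCC(=O)O)c(OC)c1
F2 | step 3 | (S)-4-benzyl-3-[(4-allyl-2,6-dimethoxyphenoxy)acetyl]oxazolidin-2-one | C=CCc1cc(OC)c(OCC(=O)N2[C@@H](Cc3ccccc3)COC2=O)c(OC)c1
F3 | step 3 | (S)-4-benzyl-3-[(2S,3R)-2-(4-allyl-2,6-dimethoxyphenoxy)-3-hydroxy-3-(3,4,5-trimethoxyphenyl)propanoyl]oxazolidin-2-one | C=CCc1cc(OC)c(O[C@H](C(=O)N2[C@@H](Cc3ccccc3)COC2=O)[C@H](O)c4cc(OC)c(OC)c(OC)c4)c(OC)c1
F4 | step 2 | ethyl 2-(4-allyl-2,6-dimethoxyphenoxy)acetate | C=CCc1cc(OC)c(OCC(=O)OCC)c(OC)c1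
F5 | step 4 | ethyl (2S,3R)-2-(4-allyl-2,6-dimethoxyphenoxy)-3-(tert-butyldimethylsilyloxy)-3-(3,4,5-trimethoxyphenyl)propanoate | C=CCc1cc(OC)c(O[C@H](C(=O)OCC)[C@H](O[Si](C)(C)C(C)(C)C)c2cc(OC)c(OC)c(OC)c2)c(OC)c1
F6 | step 4 | (2R,3R)-2-(4-allyl-2,6-dimethoxyphenoxy)-3-(tert-butyldimethylsilyloxy)-3-(3,4,5-trimethoxyphenyl)propan-1-ol | C=CCc1cc(OC)c(O[C@H](CO)[C@H](O[Si](C)(C)C(C)(C)C)c2cc(OC)c(OC)c(OC)c2)c(OC)c1
A1 | direct plan | 2-(allyloxy)-1,3-dimethoxybenzene | C=CCOc1c(OC)cccc1OC
A2 | direct plan | 3,4,5-trimethoxybenzaldehyde | COc1cc(C=O)cc(OC)c1OC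
A3 | direct plan | (1R,2R)-2-(2,6-dimethoxyphenoxy)-1-(3,4,5-trimethoxyphenyl)but-3-en-1-ol | COc1cccc(OC)c1O[C@H](C=C)[C@H](O)c1cc(OC)c(OC)c(OC)c1
A4 | direct plan | (1R,2R)-2-(2,6-dimethoxyphenoxy)-1-(3,4,5-trimethoxyphenyl)propane-1,3-diol | COc1cccc(OC)c1O[C@H](CO)[C@H](O)c1cc(OC)c(OC)c(OC)c1
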